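The readings were computed from invented constants; the scatter is artificial.

Read the flasks and the earlier runs below, then take the far end of the row first, where X stands highest.

| setting | gamma | beta | zeta | dusk | midnight | summer | winter | noon |
|---|---|---|---|---|---|---|---|---|
| Q | 0.050 M | 0.050 M | 0.050 M | 0.050 M | 0.050 M | 0.050 M | 0.050 M | 0.050 M |
| X | 0.024 M | 0.16 M | 1.3 M | 0.0200 M | 0.0600 M | 0.200 M | 0.500 M | 1.50 M |
| remark | run made earlier | run made earlier | run made earlier |  |  |  |  |  |
| time |  |  |  | 3.0 h | 3.0 h | 3.0 h | 3.0 h | 3.0 h |

- gamma (time / h: E / %, G / %): 0.250: 2, 1; 0.833: 5, 0; 1.33: 8, 1; 2.00: 7, 0; 3.00: 9, 2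
- beta (time / h: E / %, G / %): 0.250: 13, 0; 0.833: 27, 6; 1.33: 27, 11; 2.00: 24, 7; 3.00: 20, 7
- zeta (time / h: E / %, G / %): 0.250: 58, 10; 0.417: 56, 13; 0.833: 34, 5; 1.50: 13, 4; 3.00: 3, 2

(scatter of a reading: 1.5 percentage points)

- amount of E at the end, in percent of the Q charged for dusk, midnight, summer, winter, noon, in this order
- the shape of the row from first to last (hardly changes / falls, then rises / falls all the way / rises, then falls / rises all the way)

- the numbers in the tables scatter with a standard deviation of 1.5 percentage points
- "hardly changes" means that all values lie within two and a half points (for a concentration: within two and a half percent of the largest)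
- a step back or a flat step of under half a point counts as no turn

**What can you freeze in the zeta run?** The fall of E once Q has stopped feeding it. Between 1.50 h and 3.00 h, the zeta readings give 0.978 h⁻¹. That is the tail rate, the natural logarithm of how far E falls, per hour, in a stretch where Q feeds it little.

**Q was never measured. How do you know it has stopped feeding E in zeta?** At 0.250 h, E and G together already hold 68.0% of the Q charged. The Q charged in zeta is 3.85% of the X charged, so X stays close to its charge and Q falls pseudo-first-order; these scattered readings put its rate at about 4.56 h⁻¹ or faster. As an estimate, that puts Q in zeta near 0.107% at 1.50 h.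

**Your last zeta reading is small. What is the rate worth?** Little to the second digit. One standard deviation either way on that reading moves the tail rate between 0.707 h⁻¹ and 1.44 h⁻¹.

**What do you commit to?** In zeta, Q falls faster than E does, so E builds early and then runs down. For noon, I start from zeta's first E reading and apply the tail rate up to the asked time, which gives a rough 3.94%; it is rough because Q still feeds E at that first reading and noon is charged with more X than zeta. If the Q rate scales with X, dusk starts out losing Q at about 0.0701 h⁻¹, slower than the tail rate, so E at dusk stays tied to its making. I expect the row to rise, then fall.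

The forecast gave 6.5%, 15%, 21%, 12% and 3%, shape rises, then falls: “High X means Q is used up early and E has already decayed.”

The flasks give 6.34%, 14.8%, 19.0%, 9.79% and 3.70%, shape rises, then falls.

    X + G → L (k = 0.00104 L mol⁻¹ s⁻¹)
    E ⇌ D (K = 9.13, k = 2.36 × 10⁻⁴ s⁻¹)
    Q + X → E + J (k = 0.00147 L mol⁻¹ s⁻¹)
    E ⇌ G (K = 0.320, k = 4.01 × 10⁻⁴ s⁻¹)

In noon, with Q at 0% by 1.50 h, the tail rate takes E from 13.4% to 3.09% at the end, against 3.70% found. Part of that tail runs through G into L, with X still at 95% of its charge at the end: without X + G → L, noon would end with 17.5% of E instead of 3.70%. Noon's own tail is 0.860 h⁻¹. Winter, with less X and Q at 2.62% by 1.50 h, falls slower, at 0.691 h⁻¹, so the carried rate's 6.36% for winter stands below the 9.79% found.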